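The dimethylpyran ring fused to aryl ring B is the closed valence tautomer of a dienyl ortho-quinone methide. It is therefore cut first at its O–CMe2 bond and then at the ring B–CH= bond, back to a guaiacol-type phenol and prenal. In one operation phenylboronic acid ties the 4'-OH of 7-O-pivaloyl-3'-methoxydaidzein and prenal into a temporary benzodioxaborin at C5', the only free carbon ortho to O4'. Loss of PhBO unveils the quinone methide, and an oxa-6π electrocyclisation closes the pyran by O–CMe2 bond formation while ring B rearomatises. The precursor is a plain isoflavone lacking all five prenal-derived carbons. Its core comes in one pot from resorcinol and homovanillic acid.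

Key step: step 3

Remark: locants follow isoflavone usage (ring A and the pyranone C2–C8a; ring B C1'–C6' with OMe on C3', oxygen on C4' and the reacting carbon C5'). The target has no stereocentre and its non-aromatic C=C bonds lie in six-membered rings, so no stereocontrol is needed.

Step 1
Reactants: 1 resorcinol; 2 homovanillic acid
Product: 4 7-hydroxy-3-(4-hydroxy-3-methoxyphenyl)-4H-chromen-4-one (3'-methoxydaidzein), via deoxybenzoin 3 (not isolated)
Conditions: BF3·OEt2 (solvent), 85 °C; then DMF, MeSO2Cl, 10 → 70 °C; ice-water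
Reagents that add atoms: N,N-dimethylformamide (DMF), CN(C)C=O
Why: Friedel–Crafts acylation of resorcinol at C4 by the BF3-activated acid should give 3 as its boron chelate, whose acidified methylene is then C-formylated by the Vilsmeier-type iminium salt from DMF and MeSO2Cl, after which the 2-OH adds and dimethylamine is lost to close the pyranone, a one-pot deoxybenzoin route to isoflavones that is known to tolerate free phenols.

Step 2
Reactants: 4 7-hydroxy-3-(4-hydroxy-3-methoxyphenyl)-4H-chromen-4-one
Product: 5 3-(4-hydroxy-3-methoxyphenyl)-4-oxo-4H-chromen-7-yl pivalate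
Conditions: KOt-Bu (1.0 equiv), DMF, 0 °C; then PivCl (1.0 equiv), 0 °C → rt
Reagents that add atoms: pivaloyl chloride, CC(C)(C)C(=O)Cl
Why: The 7-OH is a vinylogous carboxylic acid and far more acidic than the guaiacol 4'-OH, so one equivalent of base should generate only the 7-phenoxide, which is O-acylated (regioselective phenoxide acylation) by a bulky acid chloride that in addition avoids the 4'-oxygen flanked by OMe.

Step 3
Reactants: 5 3-(4-hydroxy-3-methoxyphenyl)-4-oxo-4H-chromen-7-yl pivalate; 6 3-methylbut-2-enal (prenal); 7 phenylboronic acid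
Product: 10 3-(8-methoxy-2,2-dimethyl-2H-chromen-6-yl)-4-oxo-4H-chromen-7-yl pivalate, via benzodioxaborin 8 (not isolated), via ortho-quinone methide 9 (not isolated)
Conditions: PhB(OH)2 (1.2 equiv), prenal (2 equiv, in portions), AcOH–toluene, reflux, water separator
Reagents that add atoms: none
Why: Phenylboronic acid esterifies the only free phenol (O4') of 5 and binds prenal 6, so the aldehyde carbon is delivered through a six-membered boron-templated transition state to C5' and the resulting diol is locked as the temporary benzodioxaborin ring of 8. At reflux 8 loses PhBO in a retro-hetero-Diels–Alder fragmentation and unveils the dienyl ortho-quinone methide 9, whose O=C4'–C5'=CH–CH=CMe2 array closes by a thermal disrotatory oxa-6π electrocyclisation in which the carbonyl oxygen bonds to the CMe2 terminus, driven by rearomatisation of ring B. The closest known reaction type is the phenylboronic acid and acetic acid mediated condensation of phenols with α,β-unsaturated aldehydes to 2H-chromenes (a formal [3+3] annulation). The one ring that remains, the six-membered pyran, is thus closed pericyclically at the O–C bond after the intermolecular C–C bond is in place, and only the Z form of 9 can close, the E form feeding it by reversible protonation in the acidic medium. No stereocentre is left in 10, since C4 of racemic 8 becomes sp2. The step needs ring B over ring A, C5' over other carbons and 1,2- over 1,4-attack on the enal: the pivalate removes the 7-OH that would otherwise direct boron to C8 or C6, OMe at C3' and the chromenone at C1' block the other ortho and the para position, and the template together with the hindered CMe2 terminus holds the attack at the carbonyl carbon.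

Step 4
Reactants: 10 3-(8-methoxy-2,2-dimethyl-2H-chromen-6-yl)-4-oxo-4H-chromen-7-yl pivalate
Product: 11 7-hydroxy-3-(8-methoxy-2,2-dimethyl-2H-chromen-6-yl)-4H-chromen-4-one (target)
Conditions: K2CO3 (1.5 equiv), MeOH–THF, rt; then 1 M HCl to pH 5
Reagents that add atoms: none
Why: Methanolysis (transesterification) of an aryl ester whose leaving group is the stabilised 7-phenoxide should proceed at room temperature, the released phenoxide feeds electron density into the pyranone and so shields C2 from methoxide, and the chromene and the aryl methyl ether are inert to carbonate.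

Compound list
1 | resorcinol | Oc1cccc(O)c1 | starting material
2 | homovanillic acid, 2-(4-hydroxy-3-methoxyphenyl)acetic acid | COc1cc(CC(=O)O)ccc1O | starting material
3 | 1-(2,4-dihydroxyphenyl)-2-(4-hydroxy-3-methoxyphenyl)ethan-1-one (deoxybenzoin, not isolated) | COc1cc(CC(=O)c2ccc(O)cc2O)ccc1O | intermediate
4 | 7-hydroxy-3-(4-hydroxy-3-methoxyphenyl)-4H-chromen-4-one (3'-methoxydaidzein) | COc1cc(-c2coc3cc(O)ccc3c2=O)ccc1O | intermediate
5 | 3-(4-hydroxy-3-methoxyphenyl)-4-oxo-4H-chromen-7-yl pivalate | COc1cc(-c2coc3cc(OC(=O)C(C)(C)C)ccc3c2=O)ccc1O | intermediate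
6 | 3-methylbut-2-enal (prenal) | CC(C)=CC=O | starting material
7 | phenylboronic acid | OB(O)c1ccccc1 | starting material
8 | 3-[8-methoxy-4-(2-methylprop-1-enyl)-2-phenyl-4H-1,3,2-benzodioxaborin-6-yl]-4-oxo-4H-chromen-7-yl pivalate (racemic, not isolated) | COc1cc(-c2coc3cc(OC(=O)C(C)(C)C)ccc3c2=O)cc2c1OB(c1ccccc1)OC2C=C(C)C | intermediate
9 | 3-[(3Z)-5-methoxy-3-(3-methylbut-2-en-1-ylidene)-4-oxocyclohexa-1,5-dien-1-yl]-4-oxo-4H-chromen-7-yl pivalate (ortho-quinone methide, not isolated) | COC1=CC(c2coc3cc(OC(=O)C(C)(C)C)ccc3c2=O)=C/C(=C/C=C(C)C)C1=O | intermediate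
10 | 3-(8-methoxy-2,2-dimethyl-2H-chromen-6-yl)-4-oxo-4H-chromen-7-yl pivalate | COc1cc(-c2coc3cc(OC(=O)C(C)(C)C)ccc3c2=O)cc2c1OC(C)(C)C=C2 | intermediate
11 | 7-hydroxy-3-(8-methoxy-2,2-dimethyl-2H-chromen-6-yl)-4H-chromen-4-one | COc1cc(-c2coc3cc(O)ccc3c2=O)cc2c1OC(C)(C)C=C2 | target

Total step count: 4. Longest linear sequence: 4 (1 and 2 → 4 → 5 → 10 → 11).

Steps most likely to fail

**Risk 1 (step 3, key step).** The boron-templated attack of C5' on the aldehyde may be too slow, because this carbon is activated by one oxygen only. Prenal may then be consumed by self-condensation before ring B reacts. The fallback runs from 5 back to 10 and makes the carbon–carbon bond by palladium catalysis instead of by electrophilic substitution with the aldehyde.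
- Iodination of 5 ortho to the free phenol (NIS, cat. TsOH, MeCN, rt) should give 3-(4-hydroxy-3-iodo-5-methoxyphenyl)-4-oxo-4H-chromen-7-yl pivalate F1.
- A Heck reaction with 2-methylbut-3-en-2-ol (Pd(OAc)2, P(o-tol)3, Et3N, DMF, 90 °C) should give 3-{4-hydroxy-3-[(E)-3-hydroxy-3-methylbut-1-enyl]-5-methoxyphenyl}-4-oxo-4H-chromen-7-yl pivalate F2.
- PPTS in toluene at reflux ionises the tertiary allylic alcohol, proton loss leads to 9, and 9 closes to 10.

**Risk 2 (step 2).** The acylation may not discriminate enough between the two phenols, or the acyl group may wander between them by intermolecular transfer. The fallback runs from 4 back to 11, drops protection altogether and addresses the 4'-oxygen instead of masking the 7-oxygen.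
- KOt-Bu (2.0 equiv) in DMF forms the dianion, in which the non-conjugated 4'-phenoxide is the stronger nucleophile.
- 3-Chloro-3-methylbut-1-yne with CuCl (cat.) at 0 °C → rt should then give 7-hydroxy-3-[3-methoxy-4-(2-methylbut-3-yn-2-yloxy)phenyl]-4H-chromen-4-one F3.
- Heating in N,N-diethylaniline at 190 °C should trigger an aromatic propargyl Claisen rearrangement to 7-hydroxy-3-[4-hydroxy-3-methoxy-5-(3-methylbuta-1,2-dienyl)phenyl]-4H-chromen-4-one F4.
- A 1,5-hydrogen shift then leads to 7-hydroxy-3-[(3Z)-5-methoxy-3-(3-methylbut-2-en-1-ylidene)-4-oxocyclohexa-1,5-dien-1-yl]-4H-chromen-4-one F5, and oxa-6π closure gives 11.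

**Risk 3 (step 1).** The hot Lewis acid may erode the guaiacol methyl ether, or the C-formylation of the boron-chelated deoxybenzoin may stall so that ring closure stays incomplete. The fallback runs from 1 back to 4 and joins ring B to a finished chromenone by cross-coupling.
- Nencki acetylation of 1 (AcOH, ZnCl2, 140 °C) should give 1-(2,4-dihydroxyphenyl)ethan-1-one F6.
- DMF dimethyl acetal (toluene, 95 °C, short contact) should give (E)-1-(2,4-dihydroxyphenyl)-3-(dimethylamino)prop-2-en-1-one F7.
- I2 in MeOH at rt should effect iodinative cyclisation to 7-hydroxy-3-iodo-4H-chromen-4-one F8.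
- Suzuki–Miyaura coupling with commercial 2-methoxy-4-(4,4,5,5-tetramethyl-1,3,2-dioxaborolan-2-yl)phenol (Pd(PPh3)4, Na2CO3, dioxane–H2O, 80 °C) should give 4.

Further compounds
F1 | step 3 | 3-(4-hydroxy-3-iodo-5-methoxyphenyl)-4-oxo-4H-chromen-7-yl pivalate | COc1cc(-c2coc3cc(OC(=O)C(C)(C)C)ccc3c2=O)cc(I)c1O
F2 | step 3 | 3-{4-hydroxy-3-[(E)-3-hydroxy-3-methylbut-1-enyl]-5-methoxyphenyl}-4-oxo-4H-chromen-7-yl pivalate | COc1cc(-c2coc3cc(OC(=O)C(C)(C)C)ccc3c2=O)cc(/C=C/C(C)(C)O)c1O
F3 | step 2 | 7-hydroxy-3-[3-methoxy-4-(2-methylbut-3-yn-2-yloxy)phenyl]-4H-chromen-4-one | COc1cc(-c2coc3cc(O)ccc3c2=O)ccc1OC(C)(C)C#C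
F4 | step 2 | 7-hydroxy-3-[4-hydroxy-3-methoxy-5-(3-methylbuta-1,2-dienyl)phenyl]-4H-chromen-4-one | COc1cc(-c2coc3cc(O)ccc3c2=O)cc(C=C=C(C)C)c1O
F5 | step 2 | 7-hydroxy-3-[(3Z)-5-methoxy-3-(3-methylbut-2-en-1-ylidene)-4-oxocyclohexa-1,5-dien-1-yl]-4H-chromen-4-one | COC1=CC(c2coc3cc(O)ccc3c2=O)=C/C(=C/C=C(C)C)C1=O
F6 | step 1 | 1-(2,4-dihydroxyphenyl)ethan-1-one | CC(=O)c1ccc(O)cc1O
F7 | step 1 | (E)-1-(2,4-dihydroxyphenyl)-3-(dimethylamino)prop-2-en-1-one | CN(C)/C=C/C(=O)c1ccc(O)cc1O
F8 | step 1 | 7-hydroxy-3-iodo-4H-chromen-4-one | O=c1c(I)coc2cc(O)ccc12
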